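## Structural features

The target, 2-hydroxy-6-[2-[4-[3-[2-(4-hydroxyphenyl)ethyl]-5-methoxyphenoxy]phenyl]ethyl]-4-methoxybenzoic acid, is a linear array of four benzene rings with no stereocentre and no other ring. Ring A (4-hydroxyphenyl) is joined to C1 of ring B by a CH2–CH2 bridge. Ring B is 1,3,5-trisubstituted, with a methoxy group and the ether oxygen to ring C. Ring C is a para-phenylene whose other position carries a second CH2–CH2 bridge to C6 of ring D. Ring D is a tetrasubstituted benzoic acid (carboxyl C1, hydroxyl C2, methoxy C4, bridge C6), so the carboxyl is flanked on both sides. The fragile part is this 2-hydroxy-6-alkylbenzoic acid, which loses CO2 in hot acid or base; the two free phenols are oxidisable, and the diaryl ether and two methyl ethers must survive whatever frees the phenols. The real difficulty is differentiation of four oxygens (two methylated, two free) and attachment of an sp3 bridge ortho to a hindered carboxyl without building ring D from acyclic material. The plan uses the ortho relation between the carboxyl at C1 and the bridge at C6 of ring D: in 2,4-dimethoxybenzoic acid the carboxylate can direct a metal into the C6–H bond, the only ortho C–H, and then trap the incoming two-carbon unit as the lactone of a 3-arylisocoumarin. The same carboxyl later chelates the C2 methoxy group, which allows that ether alone to be cleaved.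

## Logic of the disconnections

The first move re-forms the O–CH3 bond at C2 of ring D and leads from 16 to 15. This oxygen is the only methylated oxygen ortho to the carboxyl, so ring D can enter with both oxygens methylated. The gain is that no differentiated resorcinol has to be made. The demand is that the forward dealkylation cuts only the chelated ether and leaves the ethers at C4 of ring D and on ring B, and the diaryl ether, alone.

The second move joins the carboxyl oxygen to the benzylic carbon of the ring C–ring D bridge, places a double bond between the two bridge carbons and puts a benzyl group on the ring A oxygen; this leads from 15 through 14 to 13. In the forward sense the lactone O–C3 bond and the O–CH2Ph bond are broken and hydrogen is added to C3=C4. The gain is that acid, phenol and saturated bridge all appear in one hydrogenation. The demand is complete hydrogenolysis of the benzylic lactone bond without attack on the diaryl ether or the arenes.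

The third move cuts 13 at the bond from C6 of ring D to the bridge carbon (C4a–C4 of the isocoumarin) and at the lactone O–C3 bond, giving 11 and 10. This is the most convergent cut: 11 is purchasable and 10 holds rings A, B and C. The demand is metalation at C6–H only and carbene transfer to the rhodacycle faster than self-reaction of 10; the ring then closes through 12.

The fourth move cuts the C(=O)–CH bond of 10, giving acyl donor 7 and one-carbon donor 9, which is made in the flask from 8. The gain is that the ylide carbon comes from a cheap salt and the ketone oxidation level from an ester. The demand is an excess of 9, because the first-formed keto sulfoxonium salt must be deprotonated, and the absence of any other electrophile in 7.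

The fifth move cuts the bond between the ether oxygen and ring C of 7, giving 5 and 6. The para ester needed for the fourth move also activates the ring for fluoride displacement, so no extra activating group is carried. The demand is attack of the phenoxide at the ring carbon and not at the ester.

The last move places a double bond in the ring A–ring B bridge of 5, giving 4, and cuts that C=C bond to 1 and to 3, formed from 2. Both partners are simple aromatic building blocks. The alkene geometry is irrelevant, but the reduction of 4 must not cleave the O-benzyl group that 10 and 13 need; catalytic hydrogenation over palladium is therefore replaced by diimide.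

## Other disconnections considered

Alternative 1: The cut is made at the two aryl–carbon bonds of the ring A–ring B bridge, with both bridge carbons supplied by propiolic acid A4. In the forward sense 1-(benzyloxy)-4-iodobenzene A3 would undergo Sonogashira coupling with A4 at room temperature. The aryl propiolate would then, on heating in the same flask with the ring B bromide benzyl 2-(benzyloxy)-6-[2-[4-(3-bromo-5-methoxyphenoxy)phenyl]ethyl]-4-methoxybenzoate A2, lose CO2 and couple again to give the diarylalkyne A1.
- In its favour: the alkyne has no geometry to control and the union is late and convergent. Every protecting group in A1 is a benzyl group, so one hydrogenation over palladium on carbon would reduce the alkyne and free both phenols and the acid. On this point it is better than the chosen plan, whose endgame needs two steps and a selective demethylation.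
- Against it: the bonds it makes are the easy ones, which the chosen plan obtains from a Wittig reaction of two purchasable partners. The tetrasubstituted ring D, the bridge ortho to the carboxyl and the diaryl ether all remain inside A2. A2 must be built with a saturated ring C–ring D bridge while an aryl bromide and two benzyl groups are carried, which excludes catalytic hydrogenation on the way. The decarboxylative coupling also needs oxidative addition into an electron-rich aryl bromide, and premature decarboxylation leads to symmetrical diarylalkyne.
- Comparison: both plans rest on precedented metal catalysis of similar functional-group tolerance (equal). Structurally the chosen plan addresses ring D directly, whereas this one postpones it. In step count A2 alone should need about as many steps as the whole chosen route.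

Alternative 2: Ring B itself is cut at the two ring bonds that join the ethynyl carbons of an aryl ethynyl ether to a four-carbon vinylketene unit. One bond runs from the aryloxy-bearing carbon to the CH next to the alkyl-bearing carbon, the other from the neighbouring CH to the carbon that becomes the phenol. In the forward sense 3-[2-(4-benzyloxyphenyl)ethyl]cyclobut-2-en-1-one A6 would be heated with tert-butyl 2-[2-(4-ethynyloxyphenyl)ethyl]-4,6-dimethoxybenzoate A7. The cyclobutenone opens to a vinylketene, which adds the alkyne in a [2+2] reaction; the 2-vinylcyclobutenone opens again, and 6π closure with tautomerisation would give the phenol A5 (Danheiser benzannulation).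
- In its favour: it needs no metal, which is better than the chosen plan on catalyst cost. It forms ring B and the diaryl ether in one operation, with the 1,3,5 pattern fixed by the mechanism, and the new phenol emerges ready for methylation.
- Against it: aryl ethynyl ethers such as A7 are awkward to prepare and polymerise readily. A6 needs a ketene–alkyne cycloaddition and dehalogenation sequence. The substitution pattern of ring B that the cascade secures is already available in purchasable 1. Ring D with its ortho bridge must still be made by separate chemistry to reach A7. After A5, O-methylation, ester cleavage, chelation-controlled demethylation and debenzylation remain.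
- Comparison: the selective demethylation question is the same as in the chosen plan (equal). Mechanistically the pericyclic cascade is elegant but is spent on a problem that is already solved. The step count should be roughly twice that of the chosen route.

Alternative 3: Ring D is cut at C1–C6 and C2–C3 and traced to the enone (E)-6-[4-[3-[2-(4-benzyloxyphenyl)ethyl]-5-methoxyphenoxy]phenyl]hex-3-en-2-one A9 and dimethyl malonate A10. In the forward sense, under methoxide in methanol, the malonate anion would add to the β-carbon of A9 and the methyl ketone enolate would then condense onto one malonate ester. This would give the cyclic β-keto ester A8, racemic and trans because C1 can equilibrate; both stereocentres vanish on aromatisation.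
- In its favour: the reagents are cheap and no precious metal is used (better on cost). The position of the carboxyl between the oxygen and the bridge is fixed by construction. The C2 oxygen is never methylated, because after dehydrogenation the free C4 hydroxyl, not the hydrogen-bonded C2 hydroxyl, is the one that methylates. No Lewis acid demethylation is therefore needed, which is better than the chosen plan on that point.
- Against it: dehydrogenation of A8 classically relies on a halogen oxidant, and the substrate carries three electron-rich arenes open to electrophilic halogenation. Two stereocentres are made only to be destroyed. The hindered, hydrogen-bonded methyl ester must be saponified under forcing conditions at the end, on an acid that decarboxylates readily. A9 needs several steps of chain extension from 5.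
- Comparison: the enolate chemistry is as reliable as the chosen key step (equal). The chosen plan is shorter by about five steps and avoids the oxidation-level adjustment.

Key step: step 5

Assumption: (4-benzyloxybenzyl)triphenylphosphonium chloride 2 is treated as a purchasable Wittig salt; the chemistry does not depend on its source.

## Route

Step 1
Reactants: 1 3-hydroxy-5-methoxybenzaldehyde; 2 (4-benzyloxybenzyl)triphenylphosphonium chloride
Product: 4 3-[2-(4-benzyloxyphenyl)ethenyl]-5-methoxyphenol (E/Z mixture), via benzylidenephosphorane 3 (not isolated)
Conditions: 2 (1.2 equiv), KOtBu (2.4 equiv), THF, 0 °C to rt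
Reagents that add atoms: none
Why: Wittig olefination with a semi-stabilised benzylidene ylide; the extra base holds the phenol as its phenoxide, which is meta to the formyl group and so hardly lowers its electrophilicity, and the alkene geometry does not matter because the double bond is reduced next.

Step 2
Reactants: 4 3-[2-(4-benzyloxyphenyl)ethenyl]-5-methoxyphenol (E/Z mixture)
Product: 5 3-[2-(4-benzyloxyphenyl)ethyl]-5-methoxyphenol
Conditions: TsNHNH2 (6 equiv, in portions), NaOAc, DME–H2O, reflux
Reagents that add atoms: none
Why: Diimide reduction; diimide formed by fragmentation of the sulfonyl hydrazide transfers H2 to the C=C bond in a concerted syn fashion and has no hydrogenolysis pathway, so both isomers of 4 should be saturated while the aryl benzyl ether is kept.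

Step 3
Reactants: 5 3-[2-(4-benzyloxyphenyl)ethyl]-5-methoxyphenol; 6 methyl 4-fluorobenzoate
Product: 7 methyl 4-[3-[2-(4-benzyloxyphenyl)ethyl]-5-methoxyphenoxy]benzoate
Conditions: 6 (1.3 equiv), Cs2CO3 (1.5 equiv), dry DMSO, 110 °C
Reagents that add atoms: none
Why: Nucleophilic aromatic substitution (addition–elimination); the para ester stabilises the Meisenheimer intermediate, fluoride is the best leaving group for this mechanism, and attack of the phenoxide at the ester carbonyl is reversible and unproductive.

Step 4
Reactants: 7 methyl 4-[3-[2-(4-benzyloxyphenyl)ethyl]-5-methoxyphenoxy]benzoate; 8 trimethylsulfoxonium iodide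
Product: 10 dimethylsulfoxonium 2-[4-[3-[2-(4-benzyloxyphenyl)ethyl]-5-methoxyphenoxy]phenyl]-2-oxoethylide, via dimethylsulfoxonium methylide 9 (not isolated)
Conditions: 8 (3 equiv), KOtBu (3 equiv), THF, reflux; then 7, THF, reflux
Reagents that add atoms: none
Why: Acylation of the Corey–Chaykovsky methylide by a methyl ester; the keto sulfoxonium salt formed first is deprotonated by excess methylide or methoxide to the carbonyl-stabilised ylide, which does not react further.

Step 5
Reactants: 10 dimethylsulfoxonium 2-[4-[3-[2-(4-benzyloxyphenyl)ethyl]-5-methoxyphenoxy]phenyl]-2-oxoethylide; 11 2,4-dimethoxybenzoic acid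
Product: 13 3-[4-[3-[2-(4-benzyloxyphenyl)ethyl]-5-methoxyphenoxy]phenyl]-6,8-dimethoxy-1H-isochromen-1-one, via keto acid 12 (not isolated)
Conditions: [Cp*RhCl2]2 (4 mol %), NaOAc (1 equiv), CF3CH2OH, 80 °C, N2; 11 (1.5 equiv), 10 added slowly
Reagents that add atoms: none
Why: The carboxylate of 11 binds the Cp*Rh fragment (trivalent rhodium) and acetate-assisted concerted metalation–deprotonation at C6–H gives a five-membered rhodacycle. The ylide carbon of 10 then binds rhodium, dimethyl sulfoxide leaves, and the rhodium carbene undergoes migratory insertion into the Rh–aryl bond, which makes the ring D C6–CH bond. Protonation of the Rh–C bond by acetic acid or the solvent releases keto acid 12 and returns the catalyst without an oxidant, because the ylide is a redox-neutral carbene source. 12 closes by 6-exo-trig attack of a carboxyl oxygen on the aryl ketone and the hemiketal loses water to give the enol lactone 13, which is conjugated with both arenes. The closest known reaction type is the annulation of benzoic acids with aroyl sulfoxonium ylides to 3-arylisocoumarins under [Cp*RhCl2]2 or [RuCl2(p-cymene)]2 catalysis. No stereocentre is formed. Site selectivity is needed and is secured because C6–H is the only C–H ortho to the carboxyl, C2 being blocked by methoxy; the stronger carboxylate director, the excess of 11 and slow addition of 10 should disfavour ylide-directed metalation of ring C and carbene self-coupling.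

Step 6
Reactants: 13 3-[4-[3-[2-(4-benzyloxyphenyl)ethyl]-5-methoxyphenoxy]phenyl]-6,8-dimethoxy-1H-isochromen-1-one
Product: 15 2-[2-[4-[3-[2-(4-hydroxyphenyl)ethyl]-5-methoxyphenoxy]phenyl]ethyl]-4,6-dimethoxybenzoic acid, via racemic dihydroisocoumarin 14 (not isolated)
Conditions: H2 (4 bar), 10% Pd/C, EtOAc–AcOH (4:1), 50 °C
Reagents that add atoms: none
Why: Catalytic hydrogenation and hydrogenolysis; the aryl benzyl ether is cleaved and the enol lactone C=C saturated to 14, whose C3–O bond is a benzylic ester bond activated by the para-aryloxy group and should be cleaved like a benzyl ester, as in the known reduction of 3-arylisocoumarins and benzylidenephthalides to bibenzyl-2-carboxylic acids.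

Step 7
Reactants: 15 2-[2-[4-[3-[2-(4-hydroxyphenyl)ethyl]-5-methoxyphenoxy]phenyl]ethyl]-4,6-dimethoxybenzoic acid
Product: 16 2-hydroxy-6-[2-[4-[3-[2-(4-hydroxyphenyl)ethyl]-5-methoxyphenoxy]phenyl]ethyl]-4-methoxybenzoic acid
Conditions: BCl3 (1 M in CH2Cl2, 4 equiv), CH2Cl2, −78 to 0 °C; then H2O
Reagents that add atoms: none
Why: Chelation-controlled demethylation; boron bound to the carboxyl oxygen and the ortho methoxy oxygen forms a six-membered chelate that activates only this O–CH3 bond toward chloride, while the non-chelated methyl ethers at C4 of ring D and on ring B and the diaryl ether should stay intact below 0 °C.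

## Compound list

1 | 3-hydroxy-5-methoxybenzaldehyde | COc1cc(O)cc(C=O)c1 | starting material
2 | (4-benzyloxybenzyl)triphenylphosphonium chloride | [Cl-].C(c1ccc(OCc2ccccc2)cc1)[P+](c1ccccc1)(c1ccccc1)c1ccccc1 | starting material
3 | [4-(benzyloxy)benzylidene]triphenylphosphorane (formed in the flask) | C(c1ccc(OCc2ccccc2)cc1)=P(c1ccccc1)(c1ccccc1)c1ccccc1 | intermediate
4 | 3-[2-(4-benzyloxyphenyl)ethenyl]-5-methoxyphenol (E/Z mixture) | COc1cc(O)cc(C=Cc2ccc(OCc3ccccc3)cc2)c1 | intermediate
5 | 3-[2-(4-benzyloxyphenyl)ethyl]-5-methoxyphenol | COc1cc(O)cc(CCc2ccc(OCc3ccccc3)cc2)c1 | intermediate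
6 | methyl 4-fluorobenzoate | COC(=O)c1ccc(F)cc1 | starting material
7 | methyl 4-[3-[2-(4-benzyloxyphenyl)ethyl]-5-methoxyphenoxy]benzoate | COC(=O)c1ccc(Oc2cc(OC)cc(CCc3ccc(OCc4ccccc4)cc3)c2)cc1 | intermediate
8 | trimethylsulfoxonium iodide | C[S+](C)(C)=O.[I-] | starting material
9 | dimethylsulfoxonium methylide (formed in the flask) | C=S(C)(C)=O | intermediate
10 | dimethylsulfoxonium 2-[4-[3-[2-(4-benzyloxyphenyl)ethyl]-5-methoxyphenoxy]phenyl]-2-oxoethylide | CS(C)(=O)=CC(=O)c1ccc(Oc2cc(OC)cc(CCc3ccc(OCc4ccccc4)cc3)c2)cc1 | intermediate
11 | 2,4-dimethoxybenzoic acid | COc1ccc(C(=O)O)c(OC)c1 | starting material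
12 | 2-[2-[4-[3-[2-(4-benzyloxyphenyl)ethyl]-5-methoxyphenoxy]phenyl]-2-oxoethyl]-4,6-dimethoxybenzoic acid (formed in the flask) | COc1cc(OC)c(C(=O)O)c(CC(=O)c2ccc(Oc3cc(OC)cc(CCc4ccc(OCc5ccccc5)cc4)c3)cc2)c1 | intermediate
13 | 3-[4-[3-[2-(4-benzyloxyphenyl)ethyl]-5-methoxyphenoxy]phenyl]-6,8-dimethoxy-1H-isochromen-1-one | COc1cc(OC)c2c(c1)C=C(c1ccc(Oc3cc(OC)cc(CCc4ccc(OCc5ccccc5)cc4)c3)cc1)OC2=O | intermediate
14 | racemic 3-[4-[3-[2-(4-hydroxyphenyl)ethyl]-5-methoxyphenoxy]phenyl]-6,8-dimethoxy-3,4-dihydro-1H-isochromen-1-one (formed in the flask) | COc1cc(OC)c2c(c1)CC(c1ccc(Oc3cc(OC)cc(CCc4ccc(O)cc4)c3)cc1)OC2=O | intermediate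
15 | 2-[2-[4-[3-[2-(4-hydroxyphenyl)ethyl]-5-methoxyphenoxy]phenyl]ethyl]-4,6-dimethoxybenzoic acid | COc1cc(OC)c(C(=O)O)c(CCc2ccc(Oc3cc(OC)cc(CCc4ccc(O)cc4)c3)cc2)c1 | intermediate
16 | 2-hydroxy-6-[2-[4-[3-[2-(4-hydroxyphenyl)ethyl]-5-methoxyphenoxy]phenyl]ethyl]-4-methoxybenzoic acid | COc1cc(CCc2ccc(O)cc2)cc(Oc2ccc(CCc3cc(OC)cc(O)c3C(=O)O)cc2)c1 | target

## Step count and least certain steps

Total step count: 7. Longest linear sequence: 7 steps (1 to 16 through 4, 5, 7, 10, 13 and 15); 11 enters at step 5.

Key step (step 5). The most likely failure is diversion of the carbene source: ylide-directed metalation of ring C of 10 and self-coupling of 10 could outrun the carboxylate-directed pathway, because the ortho methoxy group twists the carboxylate of 11 and may slow C–H cleavage. Incomplete dehydration of 12 is a lesser concern. The fallback replaces C–H activation by toluate-anion chemistry and sets out from 7. Commercial methyl 2,4-dimethoxy-6-methylbenzoate would be deprotonated at its benzylic methyl group with LiN(iPr)2 (2.2 equiv) in THF at −78 °C and acylated by 7 in a Claisen-type condensation to give methyl 2-[2-[4-[3-[2-(4-benzyloxyphenyl)ethyl]-5-methoxyphenoxy]phenyl]-2-oxoethyl]-4,6-dimethoxybenzoate F1. TsOH in hot toluene would then close the enol onto the ester with loss of methanol, and the route is rejoined at 13.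

Hydrogenation and hydrogenolysis (step 6). The reduction may stall after debenzylation and saturation of the C=C bond, because hydrogenolysis of a lactone C–O bond is slower than that of an open benzyl ester and the free acid and phenol can slow the catalyst. The fallback sets out from 14, which would then be isolated. The benzylic C–O bond would be cleaved by ionic hydrogenation (Et3SiH, CF3CO2H, CH2Cl2, 0 °C to rt): acid-assisted ionisation to the para-aryloxybenzyl cation and hydride transfer from silicon, which gives 15 with no new intermediate.

Selective demethylation (step 7). Loss of selectivity is the risk: on warming or with long exposure the non-chelated ethers on ring B or at C4 of ring D could also be cleaved, and the product acid could decarboxylate during an acidic work-up. The fallback removes the demethylation altogether by a change of protecting group and sets out from 10. Commercial 2-hydroxy-4-methoxybenzoic acid would be benzylated twice (benzyl bromide, K2CO3, DMF) to benzyl 2-(benzyloxy)-4-methoxybenzoate F2 and saponified (LiOH, THF–H2O) to 2-(benzyloxy)-4-methoxybenzoic acid F3. Annulation of F3 with 10 under the conditions of step 5 should give 8-(benzyloxy)-3-[4-[3-[2-(4-benzyloxyphenyl)ethyl]-5-methoxyphenoxy]phenyl]-6-methoxy-1H-isochromen-1-one F4. Hydrogenation of F4 under the conditions of step 6 would remove both benzyl groups and open the lactone, returning to the route at 16.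

Diaryl ether formation (step 3). A single ester is a weak activator, so the displacement may be slow, and at the temperature then required cleavage of the methyl ester (attack of phenoxide at the O-methyl group, or saponification by traces of water) may compete. The fallback replaces addition–elimination by an Ullmann-type copper-catalysed O-arylation and sets out from 5: coupling with methyl 4-iodobenzoate (CuI, picolinic acid, K3PO4, DMSO, 90 °C) should give 7 directly at lower temperature.

## Further compounds

F1 | step 5 | methyl 2-[2-[4-[3-[2-(4-benzyloxyphenyl)ethyl]-5-methoxyphenoxy]phenyl]-2-oxoethyl]-4,6-dimethoxybenzoate | COC(=O)c1c(OC)cc(OC)cc1CC(=O)c1ccc(Oc2cc(OC)cc(CCc3ccc(OCc4ccccc4)cc3)c2)cc1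
F0 | step 6 | none | none
F2 | step 7 | benzyl 2-(benzyloxy)-4-methoxybenzoate | COc1ccc(C(=O)OCc2ccccc2)c(OCc2ccccc2)c1
F3 | step 7 | 2-(benzyloxy)-4-methoxybenzoic acid | COc1ccc(C(=O)O)c(OCc2ccccc2)c1
F4 | step 7 | 8-(benzyloxy)-3-[4-[3-[2-(4-benzyloxyphenyl)ethyl]-5-methoxyphenoxy]phenyl]-6-methoxy-1H-isochromen-1-one | COc1cc(OCc2ccccc2)c2c(c1)C=C(c1ccc(Oc3cc(OC)cc(CCc4ccc(OCc5ccccc5)cc4)c3)cc1)OC2=O
F0 | step 3 | none | none
A1 | alternative 1 | benzyl 2-(benzyloxy)-6-[2-[4-[3-[2-(4-benzyloxyphenyl)ethynyl]-5-methoxyphenoxy]phenyl]ethyl]-4-methoxybenzoate | COc1cc(C#Cc2ccc(OCc3ccccc3)cc2)cc(Oc2ccc(CCc3cc(OC)cc(OCc4ccccc4)c3C(=O)OCc3ccccc3)cc2)c1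
A2 | alternative 1 | benzyl 2-(benzyloxy)-6-[2-[4-(3-bromo-5-methoxyphenoxy)phenyl]ethyl]-4-methoxybenzoate | COc1cc(Br)cc(Oc2ccc(CCc3cc(OC)cc(OCc4ccccc4)c3C(=O)OCc3ccccc3)cc2)c1
A3 | alternative 1 | 1-(benzyloxy)-4-iodobenzene | Ic1ccc(OCc2ccccc2)cc1
A4 | alternative 1 | propiolic acid | C#CC(=O)O
A5 | alternative 2 | tert-butyl 2-[2-[4-[3-[2-(4-benzyloxyphenyl)ethyl]-5-hydroxyphenoxy]phenyl]ethyl]-4,6-dimethoxybenzoate | Oc1cc(CCc2ccc(OCc3ccccc3)cc2)cc(Oc2ccc(CCc3cc(OC)cc(OC)c3C(=O)OC(C)(C)C)cc2)c1
A6 | alternative 2 | 3-[2-(4-benzyloxyphenyl)ethyl]cyclobut-2-en-1-one | O=C1C=C(CCc2ccc(OCc3ccccc3)cc2)C1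
A7 | alternative 2 | tert-butyl 2-[2-(4-ethynyloxyphenyl)ethyl]-4,6-dimethoxybenzoate | C#COc1ccc(CCc2cc(OC)cc(OC)c2C(=O)OC(C)(C)C)cc1
A8 | alternative 3 | racemic trans-methyl 6-[2-[4-[3-[2-(4-benzyloxyphenyl)ethyl]-5-methoxyphenoxy]phenyl]ethyl]-2-hydroxy-4-oxocyclohex-2-ene-1-carboxylate (one enantiomer drawn) | COC(=O)[C@@H]1[C@@H](CCc2ccc(Oc3cc(OC)cc(CCc4ccc(OCc5ccccc5)cc4)c3)cc2)CC(=O)C=C1O
A9 | alternative 3 | (E)-6-[4-[3-[2-(4-benzyloxyphenyl)ethyl]-5-methoxyphenoxy]phenyl]hex-3-en-2-one | CC(=O)/C=C/CCc1ccc(Oc2cc(OC)cc(CCc3ccc(OCc4ccccc4)cc3)c2)cc1
A10 | alternative 3 | dimethyl malonate | COC(=O)CC(=O)OC
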